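## The problem

Target 17 is a 2,3-dihydro-1-benzofuran: benzo ring A fused to dihydrofuran ring C. It carries a catechol (ring B) at C2, a resorcinol (ring D) at C3 and an (E)-3,5-dihydroxystyryl arm (ring E) at C5, and all six phenols are free.

C2 and C3 are adjacent stereocentres, both S, with the two aryl groups trans. Trans is the thermodynamically preferred arrangement, and each centre can equilibrate in its own way. C3 epimerises by enolisation while it carries a carbonyl group. C2 epimerises by reversible ionisation of the benzylic C2–O1 bond under acid. Only one centre therefore has to be set in the absolute sense, provided the second is locked before the first can be lost.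

Three features will not survive rough treatment:
- the C2–O1 bond, a para-oxygenated benzylic aryl ether, is sensitive to acid, Lewis acid and hydrogenolysis;
- the electron-rich stilbene is sensitive to acid, hydrogenation and light;
- the free catechol is oxidised by air under base.

The phenols therefore stay masked as long as possible, and hydrogenolytic deprotection is excluded.

The enabling feature is ring D. Its C1 is bonded to C3, its C3 and C5 carry the hydroxyls, and C2, C4 and C6 are CH. This is the pattern of a folded 1,3,5-triketone whose first carbonyl sits on C3. An acyl group on C3 is also what a C–H insertion of an aryl diazoacetate leaves there. The price is that a carbonyl on C3 makes C3–H acidic with the O1 phenoxide as a β leaving group, so the ring-forming chemistry must not open ring C.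

## Retrosynthesis

**17 from 16.** The four O–CH3 bonds of rings B and E are cut last. Methyl ethers are the only common phenol masks that pass carbonate, amidine base, a rhodium carbene, methoxide, aqueous hydroxide and palladium unchanged. Benzyl ethers could not be removed without touching the alkene or C2–O1, and silyl or acyl groups would not survive the basic steps. Because ring D is born as the free diol, only four ethers have to be cleaved. The forward reaction (BBr3) must spare the stilbene; any transient opening of C2–O1 recloses to trans under control of the by then fixed C3.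

**16 from 14 and 15.** The C5–vinyl bond is cut as a Heck coupling of aryl bromide 14 with styrene 15. An olefination would need a C5 formyl group that cannot be carried through enolate chemistry. The bromide is an inert spectator that is already present in the commercial acid 1. The precursor loses ring E and the alkene; the forward step must give the E alkene and tolerate the free resorcinol.

**14 from 13 (key).** Ring D is cut between the carbon attached to C3 and one neighbouring ring CH, a retro-aldol/retro-aromatisation that unfolds the arene to the acyclic triketone 13. The neighbouring cut, C3–aryl, would call for a cross-coupling at a secondary benzylic centre β to a phenoxide leaving group, or for a different carbene (see Alternative 3). The triketone cut instead traces ring D to an acyl group on C3. The forward reaction must close through the terminal methyl group and keep ring C intact.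

**13 from 8 and 10.** The bond between the acyl carbon on C3 and the first methylene of the chain is cut. The textbook forward reaction, a Claisen condensation of ester 7 with a β-diketone dianion, is the weak point of the idea. C3–H of 7 is benzylic and α to the ester, far more acidic than the conjugate acid of the dianion terminus. Proton transfer would stall the acylation and expose an enolate with a β-phenoxide. The same bond is therefore made under neutral conditions: acid 8 is converted to its chloride 11 and acylated by the bis(silyl enol ether) 10, which gives 13 through silyl enol ether 12. Diene 10 is one step from commercial 9.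

**8 from 6.** No skeletal bond is cut; C3 is inverted and the ester hydrolysed. The cis ester 6 is what the insertion delivers, and the trans ester 7 is its thermodynamic epimer, so methoxide followed by hydroxide in one flask leads to acid 8.

**6 from 5, and back to 1, 2, 3, 4.** Cutting C2–C3 opens ring C to the aryl diazoacetate 5, in which C2 is a benzylic ether CH2. The forward 1,5 C–H insertion closes ring C and sets C2 by catalyst control. Diazo ester 5 comes from arylacetate 4 by diazo transfer. Ester 4 comes from phenol 2 and benzyl bromide 3 by etherification, and 2 from acid 1 by esterification.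

## Roads not taken

**Alternative 1:** Ring A would be cut at C3a–C4 and C7–C7a. Lactone A1, a trans-4,5-diaryl butanolide, would be converted into its silyl ketene acetal A2 and heated with methyl coumalate A3. Inverse-demand Diels–Alder addition, then loss of CO2 and silanol, would give benzoate A4 with ring A newly formed.
- Merits: rings B and D are bought as arenes, the regiochemistry follows from the polarisation of the pyranone, and the stereocentres sit in a lactone with neither an enolisable C3 carbonyl next to a leaving group nor a benzylic aryl ether. In that respect it is more robust than the chosen plan.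
- Weak points: A1 needs both stereocentres set beforehand, a problem as large as the one removed. The trisubstituted ketene acetal is flanked by an aryl-bearing carbon and must react thermally. The C5 ester of A4 needs three further steps (reduction, oxidation, benzylic phosphonate olefination) where the chosen plan needs one Heck coupling. Six methyl ethers must be cleaved instead of four.
- Comparison: the chosen plan sets against the robustness of A1 a shorter sequence and an insertion that creates ring C and the C2 centre in one catalytic step.

**Alternative 2:** The C3–C3a bond would be formed by ring contraction of flavanone A5. PhI(OAc)2 and H2SO4 in trimethyl orthoformate attack C3 of the derived enol ether, ring A migrates from C4 to C3, and the trans ester A6 results. A6 is the same compound as ester 7.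
- Merits: it is the shortest access to the trans ester, it uses no diazo compound and no rhodium, and it gives trans directly.
- Weak points: A5 must be enantiopure, and flavanones racemise through ring opening to the chalcone, which the strongly acidic conditions invite. An electron-rich aryl group at C2, as here, tends to migrate itself and give an isoflavone instead of letting ring A shift.
- Comparison: this road does not address ring D at all and would feed the same triketone chemistry. As a way to 7 it is shorter than steps 1 to 5. The chosen plan sets against that a C2 centre fixed by a chiral catalyst at low temperature without acid.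

**Alternative 3:** The C2–C3 bond would be closed with ring D already in place. Hydrazone A7 is oxidised by MnO2 to the diaryldiazomethane A8, and Rh2(S-PTAD)4 (dirhodium tetrakis[(S)-(1-adamantyl)(phthalimido)acetate]) turns it into a donor/donor carbene. Insertion into the ether benzylic C–H bond gives the cis-dihydrobenzofuran A9. Heck coupling with 15 and BBr3, which would also epimerise C2 to trans, would finish the synthesis.
- Merits: it is about three steps shorter than the chosen plan, ring D is bought rather than built, and no intermediate has an acidic C3–H next to a leaving group. In step count and in the safety of C3 it is the better road.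
- Weak points: the product is cis, so the final trans geometry depends entirely on Lewis-acid ring opening and reclosure at C2 in the last step, in the presence of the stilbene. Incomplete epimerisation would leave hexaphenol diastereomers to separate. Six ethers must be cleaved.
- Comparison: the chosen plan reaches trans early under mild base, so the last step needs no epimerisation, and ring D arrives as the free diol. Its carbons come from an acetylacetone unit, which also allows labelling or variation of ring D.

Key step: step 8

Assumption: Rh2(R-PTTL)4 is taken to give the (2S,3R)-cis ester 6; if its sense of induction is the opposite, the mirror-image catalyst Rh2(S-PTTL)4 is used and nothing else changes.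

## Route

Step 1
Reactants: 1 2-(5-bromo-2-hydroxyphenyl)acetic acid
Product: 2 methyl 2-(5-bromo-2-hydroxyphenyl)acetate
Conditions: MeOH, H2SO4 (cat.), reflux
Reagents that add atoms: methanol, CO
Why: Fischer esterification; any benzofuranone formed by lactonisation is reopened by methanol, so the methyl ester with the free phenol should be the product.

Step 2
Reactants: 2 methyl 2-(5-bromo-2-hydroxyphenyl)acetate; 3 3,4-dimethoxybenzyl bromide (freshly opened)
Product: 4 methyl 2-{5-bromo-2-[(3,4-dimethoxyphenyl)methoxy]phenyl}acetate
Conditions: K2CO3, acetone, 50 °C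
Reagents that add atoms: none
Why: Williamson ether synthesis; carbonate deprotonates only the phenol, and the phenoxide is alkylated by the reactive benzylic bromide faster than the arylacetate carbon could be.

Step 3
Reactants: 4 methyl 2-{5-bromo-2-[(3,4-dimethoxyphenyl)methoxy]phenyl}acetate
Product: 5 methyl 2-{5-bromo-2-[(3,4-dimethoxyphenyl)methoxy]phenyl}-2-diazoacetate
Conditions: 4-acetamidobenzenesulfonyl azide, DBU, MeCN, 0 to 25 °C
Reagents that add atoms: 4-acetamidobenzenesulfonyl azide, CC(=O)Nc1ccc(cc1)S(=O)(=O)N=[N+]=[N-]
Why: Regitz diazo transfer to the benzylic ester enolate, the standard entry to methyl aryldiazoacetates; ethers and the aryl bromide are inert.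

Step 4
Reactants: 5 methyl 2-{5-bromo-2-[(3,4-dimethoxyphenyl)methoxy]phenyl}-2-diazoacetate
Product: 6 methyl (2S,3R)-5-bromo-2-(3,4-dimethoxyphenyl)-2,3-dihydro-1-benzofuran-3-carboxylate (cis)
Conditions: Rh2(R-PTTL)4 (dirhodium tetrakis[N-phthaloyl-(R)-tert-leucinate], 1 mol%), toluene, −78 °C
Reagents that add atoms: none
Why: Intramolecular 1,5 C–H insertion of a rhodium donor/acceptor carbene into the ether benzylic C–H bond, which oxygen and the electron-rich aryl group activate; it forms C2–C3 and closes ring C. The concerted transition state gives the cis ester, and the chiral carboxylate ligands select one of the two enantiotopic benzylic hydrogens, which sets C2 as S and with it C3.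

Step 5
Reactants: 6 methyl (2S,3R)-5-bromo-2-(3,4-dimethoxyphenyl)-2,3-dihydro-1-benzofuran-3-carboxylate
Product: 8 (2S,3S)-5-bromo-2-(3,4-dimethoxyphenyl)-2,3-dihydro-1-benzofuran-3-carboxylic acid, via trans methyl ester 7 (not isolated)
Conditions: NaOMe, MeOH/THF, 25 °C; then 2 M aq. NaOH, 25 to 40 °C; then 1 M HCl, 0 °C
Reagents that add atoms: sodium hydroxide, [Na+].[OH-]
Why: Base epimerisation through the ester enolate places the ester trans to the C2 aryl group, so C3 becomes S under thermodynamic control by C2; saponification follows in the same flask. C2 is not touched, because loss of the O1 phenoxide from the enolate would be the reverse of a 5-endo-trig closure and has poor orbital overlap.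

Step 6
Reactants: 9 4-(trimethylsilyloxy)pent-3-en-2-one
Product: 10 2,4-bis(trimethylsilyloxy)penta-1,3-diene
Conditions: LiN(i-Pr)2, THF, −78 °C; then Me3SiCl, −78 to 20 °C
Reagents that add atoms: chlorotrimethylsilane, C[Si](C)(C)Cl
Why: Kinetic deprotonation of the methyl ketone terminus and O-silylation of the dienolate, the usual preparation of 1,3-bis(silyl enol ethers); the product is used without chromatography.

Step 7
Reactants: 8 (2S,3S)-5-bromo-2-(3,4-dimethoxyphenyl)-2,3-dihydro-1-benzofuran-3-carboxylic acid; 10 2,4-bis(trimethylsilyloxy)penta-1,3-diene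
Product: 13 1-[(2S,3S)-5-bromo-2-(3,4-dimethoxyphenyl)-2,3-dihydro-1-benzofuran-3-yl]hexane-1,3,5-trione, via acid chloride 11 (not isolated), via silyl enol ether 12 (not isolated)
Conditions: Me2C=C(Cl)NMe2 (1.05 equiv), CH2Cl2, 0 to 25 °C; then 10 (1.5 equiv), CH2Cl2, −78 to 20 °C; 1 M HCl, THF, 0 °C
Reagents that add atoms: 1-chloro-N,N,2-trimethylprop-1-en-1-amine, CC(C)=C(Cl)N(C)C (supplies the chlorine of 11 only; none of its atoms remain in 13)
Why: The α-chloroenamine makes the acid chloride without free HCl or base, so neither ketene formation nor ionisation of C2–O1 is invited. The bis(silyl enol ether), a neutral equivalent of the β-diketone dianion, is then acylated at its terminal carbon in a Mukaiyama-type Claisen condensation, a known route to 1,3,5-triketones. The base-labile C3–H never meets a strong base.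

Step 8
Reactants: 13 1-[(2S,3S)-5-bromo-2-(3,4-dimethoxyphenyl)-2,3-dihydro-1-benzofuran-3-yl]hexane-1,3,5-trione
Product: 14 5-[(2S,3S)-5-bromo-2-(3,4-dimethoxyphenyl)-2,3-dihydro-1-benzofuran-3-yl]benzene-1,3-diol
Conditions: 2 M aq. KOH/MeOH (degassed, dilute), Ar, 0 to 25 °C; then 1 M HCl to pH 3, 0 °C
Reagents that add atoms: none
Why: In aqueous KOH the triketone rests as its enolates; from the small share in which the acetyl end is enolised and the carbonyl on C3 is free, the methyl carbon (chain C6) adds to that carbonyl (chain C1), and loss of water followed by enolisation of the two remaining ketones gives the aromatic diol, the one new C–C bond being C1–C6 of ring D. The closest known reaction type is the base-induced aldol cyclisation and aromatisation of 2,4,6-triketones to 5-substituted resorcinols, the laboratory counterpart of polyketide folding. Ring D closes in a 6-(enolendo)-exo-trig mode; no stereocentre is created, and C3, enolisable until the ring is aromatic, stays under thermodynamic control by C2 and so remains trans. The step needs closure through carbon and not through oxygen to a 4-pyranone, which strong base and the absence of acid secure. It also needs closure through the methyl group and not through the C3 methine onto the acetyl carbonyl; that path would build a quaternary spiro centre between ring A and the C2 aryl group and cannot aromatise, so it stays reversible while the resorcinol is an irreversible sink. Ring C must stay closed: expulsion of the O1 phenoxide from a C3 enolate is the reverse of a 5-endo-trig closure with poor overlap between the enolate p orbital and the in-plane C2–O1 bond, and the bis-enolate resting state keeps C3–H only weakly acidic. Low temperature, dilution against intermolecular aldol reactions and exclusion of oxygen are the practical safeguards.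

Step 9
Reactants: 14 5-[(2S,3S)-5-bromo-2-(3,4-dimethoxyphenyl)-2,3-dihydro-1-benzofuran-3-yl]benzene-1,3-diol; 15 3,5-dimethoxystyrene
Product: 16 5-[(2S,3S)-2-(3,4-dimethoxyphenyl)-5-[(E)-2-(3,5-dimethoxyphenyl)ethenyl]-2,3-dihydro-1-benzofuran-3-yl]benzene-1,3-diol
Conditions: Pd(OAc)2 (5 mol%), P(o-tol)3 (10 mol%), Et3N, DMF, 100 °C, Ar
Reagents that add atoms: none
Why: Mizoroki–Heck reaction; zerovalent palladium inserts into the aryl bromide, the styrene is arylated at its terminal carbon, and syn β-hydride elimination gives the E stilbene. Free phenols are tolerated, and C2 and C3 carry no acidifying group any more.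

Step 10
Reactants: 16 5-[(2S,3S)-2-(3,4-dimethoxyphenyl)-5-[(E)-2-(3,5-dimethoxyphenyl)ethenyl]-2,3-dihydro-1-benzofuran-3-yl]benzene-1,3-diol
Product: 17 4-[(2S,3S)-3-(3,5-dihydroxyphenyl)-5-[(E)-2-(3,5-dihydroxyphenyl)ethenyl]-2,3-dihydro-1-benzofuran-2-yl]benzene-1,2-diol
Conditions: BBr3 (10 equiv), CH2Cl2, −78 to 0 °C; MeOH, then H2O
Reagents that add atoms: none
Why: Lewis-acid cleavage of aryl methyl ethers by BBr3, known chemistry on 2,3-diaryl-2,3-dihydrobenzofurans. If C2–O1 ionises transiently it recloses to the trans isomer under control of the now fixed C3, so the configuration is kept; low temperature limits damage to the stilbene.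

## Compound list

1 | 2-(5-bromo-2-hydroxyphenyl)acetic acid | OC(=O)Cc1cc(Br)ccc1O | starting material
2 | methyl 2-(5-bromo-2-hydroxyphenyl)acetate | COC(=O)Cc1cc(Br)ccc1O | intermediate
3 | 3,4-dimethoxybenzyl bromide (4-(bromomethyl)-1,2-dimethoxybenzene) | COc1ccc(CBr)cc1OC | starting material
4 | methyl 2-{5-bromo-2-[(3,4-dimethoxyphenyl)methoxy]phenyl}acetate | COC(=O)Cc1cc(Br)ccc1OCc1ccc(OC)c(OC)c1 | intermediate
5 | methyl 2-{5-bromo-2-[(3,4-dimethoxyphenyl)methoxy]phenyl}-2-diazoacetate | COC(=O)C(=[N+]=[N-])c1cc(Br)ccc1OCc1ccc(OC)c(OC)c1 | intermediate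
6 | methyl (2S,3R)-5-bromo-2-(3,4-dimethoxyphenyl)-2,3-dihydro-1-benzofuran-3-carboxylate (cis) | Brc1ccc2c(c1)[C@@H](C(=O)OC)[C@@H](c1ccc(OC)c(OC)c1)O2 | intermediate
7 | methyl (2S,3S)-5-bromo-2-(3,4-dimethoxyphenyl)-2,3-dihydro-1-benzofuran-3-carboxylate (trans; not isolated) | Brc1ccc2c(c1)[C@H](C(=O)OC)[C@@H](c1ccc(OC)c(OC)c1)O2 | intermediate
8 | (2S,3S)-5-bromo-2-(3,4-dimethoxyphenyl)-2,3-dihydro-1-benzofuran-3-carboxylic acid | Brc1ccc2c(c1)[C@H](C(=O)O)[C@@H](c1ccc(OC)c(OC)c1)O2 | intermediate
9 | 4-(trimethylsilyloxy)pent-3-en-2-one (commercial silyl enol ether of acetylacetone, alkene geometry as supplied) | CC(=O)C=C(C)O[Si](C)(C)C | starting material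
10 | 2,4-bis(trimethylsilyloxy)penta-1,3-diene | C=C(O[Si](C)(C)C)C=C(C)O[Si](C)(C)C | intermediate
11 | (2S,3S)-5-bromo-2-(3,4-dimethoxyphenyl)-2,3-dihydro-1-benzofuran-3-carbonyl chloride (not isolated) | Brc1ccc2c(c1)[C@H](C(Cl)=O)[C@@H](c1ccc(OC)c(OC)c1)O2 | intermediate
12 | 1-[(2S,3S)-5-bromo-2-(3,4-dimethoxyphenyl)-2,3-dihydro-1-benzofuran-3-yl]-5-(trimethylsilyloxy)hex-4-ene-1,3-dione (not isolated) | Brc1ccc2c(c1)[C@H](C(=O)CC(=O)C=C(C)O[Si](C)(C)C)[C@@H](c1ccc(OC)c(OC)c1)O2 | intermediate
13 | 1-[(2S,3S)-5-bromo-2-(3,4-dimethoxyphenyl)-2,3-dihydro-1-benzofuran-3-yl]hexane-1,3,5-trione (drawn as the triketo form; enol tautomers expected) | Brc1ccc2c(c1)[C@H](C(=O)CC(=O)CC(C)=O)[C@@H](c1ccc(OC)c(OC)c1)O2 | intermediate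
14 | 5-[(2S,3S)-5-bromo-2-(3,4-dimethoxyphenyl)-2,3-dihydro-1-benzofuran-3-yl]benzene-1,3-diol | Brc1ccc2c(c1)[C@H](c1cc(O)cc(O)c1)[C@@H](c1ccc(OC)c(OC)c1)O2 | intermediate
15 | 3,5-dimethoxystyrene (1-ethenyl-3,5-dimethoxybenzene) | C=Cc1cc(OC)cc(OC)c1 | starting material
16 | 5-[(2S,3S)-2-(3,4-dimethoxyphenyl)-5-[(E)-2-(3,5-dimethoxyphenyl)ethenyl]-2,3-dihydro-1-benzofuran-3-yl]benzene-1,3-diol | COc1cc(OC)cc(/C=C/c2ccc3c(c2)[C@H](c2cc(O)cc(O)c2)[C@@H](c2ccc(OC)c(OC)c2)O3)c1 | intermediate
17 | 4-[(2S,3S)-3-(3,5-dihydroxyphenyl)-5-[(E)-2-(3,5-dihydroxyphenyl)ethenyl]-2,3-dihydro-1-benzofuran-2-yl]benzene-1,2-diol | Oc1cc(O)cc(/C=C/c2ccc3c(c2)[C@H](c2cc(O)cc(O)c2)[C@@H](c2ccc(O)c(O)c2)O3)c1 | target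

## Step count and least certain steps

Total: 10 steps. Longest linear sequence: 9 steps (steps 1 to 5 and 7 to 10); step 6 is a one-step side branch.

**Step 8 (key step).** The most likely failure is enolisation at C3 of the triketone under hydroxide. It can be followed by expulsion of the O1 phenoxide, which opens ring C and erases both stereocentres, or by aldol attack of C3 on the acetyl carbonyl. Retro-Claisen cleavage of the β-diketone units by hydroxide and closure of some material through the cis epimer are further risks. Any cis diastereomer must be removed at 14, because acid-induced inversion of C2 in step 10 would carry it into the enantiomeric series.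

Fallback, setting out from acid 8 through its chloride 11 and returning at 14: the ring is closed in the resorcylate manner, where a doubly activated methylene is the nucleophile and weak base suffices. Methyl 3,5-dioxohexanoate is silylated exhaustively (Me3SiCl/Et3N, then twice LiN(i-Pr)2/Me3SiCl) to 1-methoxy-1,3,5-tris(trimethylsilyloxy)hexa-1,3,5-triene F1. Under the conditions of step 7, F1 is acylated by 11 at its terminal carbon and gives, after hydrolytic work-up, methyl 7-[(2S,3S)-5-bromo-2-(3,4-dimethoxyphenyl)-2,3-dihydro-1-benzofuran-3-yl]-3,5,7-trioxoheptanoate F2. A buffer near pH 9 or Et3N closes F2 by aldol attack of its C2 on the C7 ketone to methyl 2-[(2S,3S)-5-bromo-2-(3,4-dimethoxyphenyl)-2,3-dihydro-1-benzofuran-3-yl]-4,6-dihydroxybenzoate F3. Aqueous KOH at reflux, acidification and brief warming saponify and decarboxylate the β-resorcylic acid to 14, at a stage where C3 is no longer acidic.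

**Step 7.** Acylation may occur through oxygen or through the central carbon of the dienol ether. The hindered secondary acid chloride may react slowly. The silyl chloride and HCl present during work-up may cyclodehydrate the triketone to a 4-pyranone.

Fallback, setting out from the trans methyl ester 7 (isolated by stopping step 5 before hydroxide is added) and returning at 13: classical Claisen acylation of the dianion of acetylacetone (NaH, then n-BuLi, THF, 0 °C, excess dianion) by ester 7. Proton transfer from C3 will compete and return ester, which is recycled; no new compound is made.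

**Step 4.** Enantioselection or cis selectivity may be insufficient for this substrate. The benzylic ether is more electron-rich and the carbene aryl group bears a bromine, both departures from the simplest cases. Carbene dimerisation may compete at the low temperature needed for selectivity.

Fallback, setting out from ester 4 and returning at acid 8: catalyst control is replaced by auxiliary control with separation of diastereomers.
- LiOH hydrolyses 4 to 2-{5-bromo-2-[(3,4-dimethoxyphenyl)methoxy]phenyl}acetic acid F4.
- Carbodiimide coupling with (2S)-2-hydroxy-1-(pyrrolidin-1-yl)propan-1-one gives (2S)-1-oxo-1-(pyrrolidin-1-yl)propan-2-yl 2-{5-bromo-2-[(3,4-dimethoxyphenyl)methoxy]phenyl}acetate F5.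
- Diazo transfer as in step 3 gives (2S)-1-oxo-1-(pyrrolidin-1-yl)propan-2-yl 2-{5-bromo-2-[(3,4-dimethoxyphenyl)methoxy]phenyl}-2-diazoacetate F6.
- Insertion with Rh2(DOSP)4 (dirhodium tetrakis[N-(4-dodecylbenzenesulfonyl)prolinate]) of the appropriate hand gives (2S)-1-oxo-1-(pyrrolidin-1-yl)propan-2-yl (2S,3S)-5-bromo-2-(3,4-dimethoxyphenyl)-2,3-dihydro-1-benzofuran-3-carboxylate F7. The matched pairing of auxiliary and catalyst enantiomers is chosen by trial.
- F7 is freed of minor diastereomers by chromatography or crystallisation and saponified with LiOH to 8.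

**Step 10.** The C2–O1 bond may ionise and the cation be captured by bromide or by the electron-rich rings instead of reclosing. HBr may add to the stilbene or trigger its cationic oligomerisation. The catechol ethers may be cleaved incompletely.

Fallback, setting out from 14 and returning at 17: the Lewis acid is used before the stilbene exists and the last deprotection becomes a mild methanolysis.
- BBr3 converts 14 into 4-[(2S,3S)-5-bromo-3-(3,5-dihydroxyphenyl)-2,3-dihydro-1-benzofuran-2-yl]benzene-1,2-diol F8.
- Ac2O/pyridine gives its tetraacetate, 4-[(2S,3S)-5-bromo-3-(3,5-diacetoxyphenyl)-2,3-dihydro-1-benzofuran-2-yl]-1,2-phenylene diacetate F9.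
- Heck coupling under the conditions of step 9 with purchased 3,5-diacetoxystyrene gives the hexaacetate of the target F10.
- Degassed K2CO3/MeOH at 0 °C removes the acetates to give 17.

## Further compounds

F1 | step 8 | 1-methoxy-1,3,5-tris(trimethylsilyloxy)hexa-1,3,5-triene | COC(O[Si](C)(C)C)=CC(O[Si](C)(C)C)=CC(O[Si](C)(C)C)=C
F2 | step 8 | methyl 7-[(2S,3S)-5-bromo-2-(3,4-dimethoxyphenyl)-2,3-dihydro-1-benzofuran-3-yl]-3,5,7-trioxoheptanoate | Brc1ccc2c(c1)[C@H](C(=O)CC(=O)CC(=O)CC(=O)OC)[C@@H](c1ccc(OC)c(OC)c1)O2
F3 | step 8 | methyl 2-[(2S,3S)-5-bromo-2-(3,4-dimethoxyphenyl)-2,3-dihydro-1-benzofuran-3-yl]-4,6-dihydroxybenzoate | Brc1ccc2c(c1)[C@H](c1cc(O)cc(O)c1C(=O)OC)[C@@H](c1ccc(OC)c(OC)c1)O2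
F0 | step 7 | none | none
F4 | step 4 | 2-{5-bromo-2-[(3,4-dimethoxyphenyl)methoxy]phenyl}acetic acid | OC(=O)Cc1cc(Br)ccc1OCc1ccc(OC)c(OC)c1
F5 | step 4 | (2S)-1-oxo-1-(pyrrolidin-1-yl)propan-2-yl 2-{5-bromo-2-[(3,4-dimethoxyphenyl)methoxy]phenyl}acetate | C[C@H](OC(=O)Cc1cc(Br)ccc1OCc1ccc(OC)c(OC)c1)C(=O)N1CCCC1
F6 | step 4 | (2S)-1-oxo-1-(pyrrolidin-1-yl)propan-2-yl 2-{5-bromo-2-[(3,4-dimethoxyphenyl)methoxy]phenyl}-2-diazoacetate | C[C@H](OC(=O)C(=[N+]=[N-])c1cc(Br)ccc1OCc1ccc(OC)c(OC)c1)C(=O)N1CCCC1
F7 | step 4 | (2S)-1-oxo-1-(pyrrolidin-1-yl)propan-2-yl (2S,3S)-5-bromo-2-(3,4-dimethoxyphenyl)-2,3-dihydro-1-benzofuran-3-carboxylate | Brc1ccc2c(c1)[C@H](C(=O)O[C@@H](C)C(=O)N1CCCC1)[C@@H](c1ccc(OC)c(OC)c1)O2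
F8 | step 10 | 4-[(2S,3S)-5-bromo-3-(3,5-dihydroxyphenyl)-2,3-dihydro-1-benzofuran-2-yl]benzene-1,2-diol | Brc1ccc2c(c1)[C@H](c1cc(O)cc(O)c1)[C@@H](c1ccc(O)c(O)c1)O2
F9 | step 10 | 4-[(2S,3S)-5-bromo-3-(3,5-diacetoxyphenyl)-2,3-dihydro-1-benzofuran-2-yl]-1,2-phenylene diacetate | Brc1ccc2c(c1)[C@H](c1cc(OC(C)=O)cc(OC(C)=O)c1)[C@@H](c1ccc(OC(C)=O)c(OC(C)=O)c1)O2
F10 | step 10 | hexaacetate of 17: 4-[(2S,3S)-3-(3,5-diacetoxyphenyl)-5-[(E)-2-(3,5-diacetoxyphenyl)ethenyl]-2,3-dihydro-1-benzofuran-2-yl]-1,2-phenylene diacetate | CC(=O)Oc1cc(OC(C)=O)cc(/C=C/c2ccc3c(c2)[C@H](c2cc(OC(C)=O)cc(OC(C)=O)c2)[C@@H](c2ccc(OC(C)=O)c(OC(C)=O)c2)O3)c1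
A1 | alternative 1 | (4R,5S)-5-(3,4-dimethoxyphenyl)-4-(3,5-dimethoxyphenyl)oxolan-2-one (trans lactone) | O=C1C[C@H](c2cc(OC)cc(OC)c2)[C@@H](c2ccc(OC)c(OC)c2)O1
A2 | alternative 1 | tert-butyl{[(4R,5S)-5-(3,4-dimethoxyphenyl)-4-(3,5-dimethoxyphenyl)-4,5-dihydrofuran-2-yl]oxy}dimethylsilane | CC(C)(C)[Si](C)(C)OC1=C[C@H](c2cc(OC)cc(OC)c2)[C@@H](c2ccc(OC)c(OC)c2)O1
A3 | alternative 1 | methyl coumalate (methyl 2-oxo-2H-pyran-5-carboxylate) | COC(=O)C1=COC(=O)C=C1
A4 | alternative 1 | methyl (2S,3S)-2-(3,4-dimethoxyphenyl)-3-(3,5-dimethoxyphenyl)-2,3-dihydro-1-benzofuran-5-carboxylate | COC(=O)c1ccc2c(c1)[C@H](c1cc(OC)cc(OC)c1)[C@@H](c1ccc(OC)c(OC)c1)O2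
A5 | alternative 2 | (2S)-6-bromo-2-(3,4-dimethoxyphenyl)-2,3-dihydro-4H-chromen-4-one | O=C1C[C@@H](c2ccc(OC)c(OC)c2)Oc2ccc(Br)cc12
A6 | alternative 2 | methyl (2S,3S)-5-bromo-2-(3,4-dimethoxyphenyl)-2,3-dihydro-1-benzofuran-3-carboxylate | Brc1ccc2c(c1)[C@H](C(=O)OC)[C@@H](c1ccc(OC)c(OC)c1)O2
A7 | alternative 3 | hydrazone of {5-bromo-2-[(3,4-dimethoxyphenyl)methoxy]phenyl}(3,5-dimethoxyphenyl)methanone | NN=C(c1cc(OC)cc(OC)c1)c1cc(Br)ccc1OCc1ccc(OC)c(OC)c1
A8 | alternative 3 | 4-bromo-2-[diazo(3,5-dimethoxyphenyl)methyl]-1-[(3,4-dimethoxyphenyl)methoxy]benzene | [N-]=[N+]=C(c1cc(OC)cc(OC)c1)c1cc(Br)ccc1OCc1ccc(OC)c(OC)c1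
A9 | alternative 3 | (2R,3S)-5-bromo-2-(3,4-dimethoxyphenyl)-3-(3,5-dimethoxyphenyl)-2,3-dihydro-1-benzofuran (cis) | Brc1ccc2c(c1)[C@H](c1cc(OC)cc(OC)c1)[C@H](c1ccc(OC)c(OC)c1)O2
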